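## Retrosynthetic overview

1. Ring numbering: C1 = carbinol carbon, C3 = CHBr, C4 = CMeCl. The enabling feature is that the oxygen on C1 and the chlorine on C4 sit cis and 1,4 across the six-membered ring, with bromine on C3 anti to both. The halogenated ring is therefore a ring-opened 3-endo-bromo-4-methyl-7-oxabicyclo[2.2.1]heptane.
2. Key disconnection: the C3–C4 bond is made as a trisubstituted alkene by ring-closing metathesis of acyclic diene 5. In the same flask NBS and the C1 hydroxyl turn that alkene into bromo-oxanorbornane 7 (carbocycle first, oxygen bridge second).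
3. The temporary bridge is opened at C4 by chloride with retention, through the bromonium ion of the neighbouring C3–Br (TiCl4). This is the only C–Cl bond-forming step.
4. C1, the only stereocentre of 5, comes from enantioselective allylboration of α-ketoester 4 (dimethyl oxalate plus the homomethallyl Grignard reagent).
5. The side chain is attached last: Weinreb amide 9 plus the Grignard reagent of (R)-allylic silyl ether 12 (Shi epoxidation, epoxide-to-allyl-silyl-ether isomerisation), then Peterson methylenation with desilylation.

Key step: step 3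

Remark on the chemistry: read from the SMILES, the target is (1S,3R,4R) in the ring (C1–OH cis to C4–Cl, trans to C3–Br) and (R) at the side-chain carbinol; the route is laid out for exactly this isomer.

## Route

Step 1
Reactants: 1 4-bromo-2-methylbut-1-ene; 2 dimethyl oxalate
Product: 4 methyl 5-methyl-2-oxohex-5-enoate, via Grignard reagent 3 (not isolated)
Conditions: 1, Mg turnings, THF, 35 °C; then cannulated into 2 (2.0 equiv), THF, −78 °C; aq NH4Cl
Reagents that add atoms: none
Why: Acylation of a Grignard reagent by an oxalate diester (inverse addition, excess diester, −78 °C) should stop at the α-ketoester because the magnesium hemiketal collapses only on work-up; no stereocentre is formed.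

Step 2
Reactants: 4 methyl 5-methyl-2-oxohex-5-enoate
Product: 5 methyl (2S)-2-hydroxy-5-methyl-2-(prop-2-en-1-yl)hex-5-enoate
Conditions: allylB(pin) (1.5 equiv), chiral valine-derived aminophenol organocatalyst (3 mol %), NaOtBu (10 mol %), MeOH (2 equiv), toluene, 4 °C
Reagents that add atoms: allylboronic acid pinacol ester, C=CCB1OC(C)(C)C(C)(C)O1
Why: Catalytic enantioselective allylboration of an α-ketoester: the aminophenol exchanges onto boron and delivers allyl through a closed chair-like transition state in which the ester is held by the catalyst's hydrogen-bond donor; the catalyst antipode is chosen so that allyl adds to the Si face of the ketone, which sets the (S)-tertiary carbinol (the future C1).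

Step 3
Reactants: 5 methyl (2S)-2-hydroxy-5-methyl-2-(prop-2-en-1-yl)hex-5-enoate
Product: 7 methyl (1S,3R,4R)-3-bromo-4-methyl-7-oxabicyclo[2.2.1]heptane-1-carboxylate, via cyclohexenol ester 6 (not isolated)
Conditions: RuCl2(=CHPh)(PCy3)(H2IMes) (second-generation Grubbs catalyst, 2 mol %), CH2Cl2 (0.02 M), 40 °C, argon sparge; then 0 °C, NBS (1.1 equiv), exclusion of light
Reagents that add atoms: N-bromosuccinimide, O=C1CCC(=O)N1Br
Why: The ruthenium alkylidene engages the allyl terminus and closes the ring on the 1,1-disubstituted alkene through a ruthenacyclobutane, expelling ethene and creating the C3–C4 bond (future CHBr–CMeCl) as a trisubstituted alkene; NBS then forms a bromonium ion on this alkene and the C1 hydroxyl, 1,4 across the ring, opens it at the tertiary carbon to give the oxygen bridge. The closest known reaction types are ring-closing olefin metathesis to 1-methylcyclohexenes and the bromoetherification of 4-substituted cyclohex-3-en-1-ols to 2-bromo-7-oxabicyclo[2.2.1]heptanes (1,4-cineole series). The carbocycle closes by ring-closing metathesis (six-membered, no stereochemical issue) and the tetrahydrofuran ring by 5-exo, Markovnikov opening of the bromonium ion. Both new stereocentres are set by the C1 carbinol alone: because the nucleophile is the C1 oxygen itself, the new C4–O bond must lie cis to C1–O, and anti opening then places bromine at C3 on the opposite face (endo, anti to the bridge). The step needs cyclisation in preference to oligomerisation, secured by dilution, removal of ethene and the unstrained six-membered ring, and capture of the bromonium ion by OH rather than by the ester carbonyl, secured by the five-membered mode at the tertiary carbon, the poor nucleophilicity of a methyl ester and the reversibility of bromonium formation on the unproductive face.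

Step 4
Reactants: 7 methyl (1S,3R,4R)-3-bromo-4-methyl-7-oxabicyclo[2.2.1]heptane-1-carboxylate
Product: 8 (1S,3R,4R)-3-bromo-N-methoxy-N,4-dimethyl-7-oxabicyclo[2.2.1]heptane-1-carboxamide
Conditions: MeNH(OMe)·HCl (3 equiv), iPrMgCl (6 equiv), THF, −20 → 0 °C
Reagents that add atoms: N,O-dimethylhydroxylamine hydrochloride, CNOC.Cl
Why: Aminolysis of the ester by the chloromagnesium amide (Weinreb amide formation); the bridgehead ester has no α-hydrogen, and the rigid bromo ether has neither a free hydroxyl nor a β-hydrogen antiperiplanar to bromine, so it should tolerate the basic reagent.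

Step 5
Reactants: 8 (1S,3R,4R)-3-bromo-N-methoxy-N,4-dimethyl-7-oxabicyclo[2.2.1]heptane-1-carboxamide
Product: 9 (1S,3R,4R)-3-bromo-4-chloro-1-hydroxy-N-methoxy-N,4-dimethylcyclohexane-1-carboxamide
Conditions: TiCl4 (2.5 equiv), CH2Cl2, −78 → −30 °C; aq NaHCO3
Reagents that add atoms: titanium tetrachloride, Cl[Ti](Cl)(Cl)Cl
Why: Lewis-acid cleavage of a bridged tertiary ether with neighbouring-group participation: TiCl4 chelated between the amide carbonyl and O7 ionises the O7–C4 bond while the antiperiplanar endo bromine bridges from the opposite face, and chloride opens the bromonium ion at the tertiary carbon from the face the oxygen has left, so C4 receives chlorine with retention (cis to C1–OH, trans to Br); the carboxamide on C1 prevents ionisation at that bridgehead.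

Step 6
Reactants: 10 5-bromo-2-methylpent-2-ene
Product: 11 (3R)-3-(2-bromoethyl)-2,2-dimethyloxirane
Conditions: D-fructose-derived Shi ketone (0.3 equiv), Oxone (2KHSO5·KHSO4·K2SO4), K2CO3, Bu4NHSO4, MeCN–dimethoxymethane–aq Na2B4O7 buffer (pH 10.5), 0 °C
Reagents that add atoms: potassium peroxymonosulfate, [K+].[O-]S(=O)(=O)OO
Why: Shi asymmetric epoxidation: the chiral dioxirane transfers oxygen to the trisubstituted alkene through a spiro transition state, and the D-fructose-derived ketone should give the (R)-epoxide; the primary bromide is expected to survive at 0 °C.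

Step 7
Reactants: 11 (3R)-3-(2-bromoethyl)-2,2-dimethyloxirane
Product: 12 tert-butyl{[(3R)-5-bromo-2-methylpent-1-en-3-yl]oxy}dimethylsilane
Conditions: TBSOTf (1.3 equiv), 2,6-lutidine (3 equiv), toluene, −78 → 23 °C
Reagents that add atoms: tert-butyldimethylsilyl trifluoromethanesulfonate, CC(C)(C)[Si](C)(C)OS(=O)(=O)C(F)(F)F
Why: Silyl triflate–amine isomerisation of an epoxide to an allylic silyl ether: O-silylation, opening at the tertiary carbon and loss of a methyl proton to the hindered base give the isopropenyl carbinol already protected; the secondary C–O bond is never broken, so the (R) configuration is retained.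

Step 8
Reactants: 9 (1S,3R,4R)-3-bromo-4-chloro-1-hydroxy-N-methoxy-N,4-dimethylcyclohexane-1-carboxamide; 12 tert-butyl{[(3R)-5-bromo-2-methylpent-1-en-3-yl]oxy}dimethylsilane
Product: 14 (4R)-1-[(1S,3R,4R)-3-bromo-4-chloro-1-hydroxy-4-methylcyclohexyl]-4-[(tert-butyldimethylsilyl)oxy]-5-methylhex-5-en-1-one, via Grignard reagent 13 (not isolated)
Conditions: 12, Mg, THF, 40 °C; 9, iPrMgCl (1.0 equiv), THF, −20 °C, then 13 (1.6 equiv), −20 → 0 °C; aq NH4Cl
Reagents that add atoms: none
Why: Weinreb ketone synthesis: the Grignard reagent adds once and the five-membered magnesium chelate holds the tetrahedral intermediate until work-up; the C1 hydroxyl is masked as its magnesium alkoxide, and alkylmagnesium halides at or below 0 °C should neither exchange with nor eliminate the secondary bromide and tertiary chloride, so no stereocentre is touched.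

Step 9
Reactants: 14 (4R)-1-[(1S,3R,4R)-3-bromo-4-chloro-1-hydroxy-4-methylcyclohexyl]-4-[(tert-butyldimethylsilyl)oxy]-5-methylhex-5-en-1-one
Product: 15 (5R)-2-[(1S,3R,4R)-3-bromo-4-chloro-1-hydroxy-4-methylcyclohexyl]-5-[(tert-butyldimethylsilyl)oxy]-6-methyl-1-(trimethylsilyl)hept-6-en-2-ol (mixture of epimers at C2 of the chain)
Conditions: Me3SiCH2MgCl (4 equiv), anhydrous CeCl3 (4 equiv), THF, −78 → 0 °C; aq NH4Cl
Reagents that add atoms: (trimethylsilyl)methylmagnesium chloride, C[Si](C)(C)C[Mg]Cl
Why: First half of a Peterson olefination: the weakly basic, oxophilic organocerium reagent should add to the hindered α-hydroxy ketone without enolisation or elimination of the halides; the configuration of the new carbinol is irrelevant because it is destroyed in step 10.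

Step 10
Reactants: 15 (5R)-2-[(1S,3R,4R)-3-bromo-4-chloro-1-hydroxy-4-methylcyclohexyl]-5-[(tert-butyldimethylsilyl)oxy]-6-methyl-1-(trimethylsilyl)hept-6-en-2-ol
Product: 16 (1S,3R,4R)-3-bromo-4-chloro-1-[(5R)-5-hydroxy-6-methylhepta-1,6-dien-2-yl]-4-methylcyclohexan-1-ol
Conditions: HF·pyridine, MeCN, 0 → 23 °C
Reagents that add atoms: none
Why: Acid-induced Peterson elimination of the β-hydroxysilane (ionisation at the carbinol that is β to silicon, then loss of the silyl group) should give the 1,1-disubstituted alkene regiospecifically, and the same fluoride medium cleaves the TBS ether; no stereocentre is involved.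

## Compound list

1 | 4-bromo-2-methylbut-1-ene | C=C(C)CCBr | starting material
2 | dimethyl oxalate | COC(=O)C(=O)OC | starting material
3 | (3-methylbut-3-en-1-yl)magnesium bromide (not isolated) | C=C(C)CC[Mg]Br | intermediate
4 | methyl 5-methyl-2-oxohex-5-enoate | COC(=O)C(=O)CCC(C)=C | intermediate
5 | methyl (2S)-2-hydroxy-5-methyl-2-(prop-2-en-1-yl)hex-5-enoate | COC(=O)[C@](CC=C)(O)CCC(C)=C | intermediate
6 | methyl (1S)-1-hydroxy-4-methylcyclohex-3-ene-1-carboxylate (not isolated) | COC(=O)[C@]1(O)CCC(C)=CC1 | intermediate
7 | methyl (1S,3R,4R)-3-bromo-4-methyl-7-oxabicyclo[2.2.1]heptane-1-carboxylate | COC(=O)[C@]1(O2)CC[C@]2(C)[C@H](Br)C1 | intermediate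
8 | (1S,3R,4R)-3-bromo-N-methoxy-N,4-dimethyl-7-oxabicyclo[2.2.1]heptane-1-carboxamide | CON(C)C(=O)[C@]1(O2)CC[C@]2(C)[C@H](Br)C1 | intermediate
9 | (1S,3R,4R)-3-bromo-4-chloro-1-hydroxy-N-methoxy-N,4-dimethylcyclohexane-1-carboxamide | CON(C)C(=O)[C@]1(O)CC[C@@](C)(Cl)[C@H](Br)C1 | intermediate
10 | 5-bromo-2-methylpent-2-ene | CC(C)=CCCBr | starting material
11 | (3R)-3-(2-bromoethyl)-2,2-dimethyloxirane | CC1(C)[C@H](O1)CCBr | intermediate
12 | tert-butyl{[(3R)-5-bromo-2-methylpent-1-en-3-yl]oxy}dimethylsilane | C=C(C)[C@H](O[Si](C)(C)C(C)(C)C)CCBr | intermediate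
13 | {(3R)-3-[(tert-butyldimethylsilyl)oxy]-4-methylpent-4-en-1-yl}magnesium bromide (not isolated) | C=C(C)[C@H](O[Si](C)(C)C(C)(C)C)CC[Mg]Br | intermediate
14 | (4R)-1-[(1S,3R,4R)-3-bromo-4-chloro-1-hydroxy-4-methylcyclohexyl]-4-[(tert-butyldimethylsilyl)oxy]-5-methylhex-5-en-1-one | C=C(C)[C@H](O[Si](C)(C)C(C)(C)C)CCC(=O)[C@]1(O)CC[C@@](C)(Cl)[C@H](Br)C1 | intermediate
15 | (5R)-2-[(1S,3R,4R)-3-bromo-4-chloro-1-hydroxy-4-methylcyclohexyl]-5-[(tert-butyldimethylsilyl)oxy]-6-methyl-1-(trimethylsilyl)hept-6-en-2-ol (epimers at chain C2) | C=C(C)[C@H](O[Si](C)(C)C(C)(C)C)CCC(O)(C[Si](C)(C)C)[C@]1(O)CC[C@@](C)(Cl)[C@H](Br)C1 | intermediate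
16 | (1S,3R,4R)-3-bromo-4-chloro-1-[(5R)-5-hydroxy-6-methylhepta-1,6-dien-2-yl]-4-methylcyclohexan-1-ol | C=C(C)[C@H](O)CCC(=C)[C@]1(O)CC[C@@](C)(Cl)[C@H](Br)C1 | target

## Step count and risks

Total steps: 10. Longest linear sequence: 8 (steps 1–5, then 8–10); steps 6 and 7 build the side-chain fragment.

Steps most likely to fail:

1. Step 5 (chloride opening of the oxygen bridge). The O7–C4 bond may ionise without effective bromine participation and then lose a proton to give alkenes, chloride may enter at the secondary carbon with migration of bromine, or the ether may resist cleavage at temperatures the N-methoxy amide tolerates. The fallback sets out from 6 and returns at 9; it adds the halogens intermolecularly instead of through the bridge. Compound 6 is isolated after the metathesis stage of step 3 (NBS left out), and trifluoroacetic anhydride/pyridine blocks its hydroxyl as methyl (1S)-4-methyl-1-[(trifluoroacetyl)oxy]cyclohex-3-ene-1-carboxylate F1, which can no longer cyclise. Bu4NBrCl2 in CH2Cl2 at −40 °C should add BrCl anti and in the Markovnikov sense; methyl (1S,3R,4R)-3-bromo-4-chloro-4-methyl-1-[(trifluoroacetyl)oxy]cyclohexane-1-carboxylate F2 is separated by chromatography from its (3S,4S) diastereomer. NaHCO3 in methanol removes the trifluoroacetate to give methyl (1S,3R,4R)-3-bromo-4-chloro-1-hydroxy-4-methylcyclohexane-1-carboxylate F3, and aminolysis under the conditions of step 4 converts F3 into 9. The cost is that facial control by the C1 oxygen is lost, so a diastereomer separation has to be accepted.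

2. Step 2 (enantioselective allylboration). Facial discrimination may be insufficient for a ketoester whose two flanks are an ester and an unbranched alkyl chain, which would erode the enantiopurity of the one stereocentre that controls the ring. The fallback sets out from Grignard reagent 3 and returns at 5; it takes C1 from a Sharpless epoxidation. CuI-catalysed addition of 3 to propargyl alcohol should give 5-methyl-2-methylidenehex-5-en-1-ol F4. Epoxidation with Ti(OiPr)4, D-(−)-diethyl tartrate and tBuOOH (4 Å sieves, CH2Cl2, −20 °C) should give [(2R)-2-(3-methylbut-3-en-1-yl)oxiran-2-yl]methanol F5. VinylMgBr with catalytic CuI opens the epoxide at its CH2 terminus to give (2S)-5-methyl-2-(prop-2-en-1-yl)hex-5-ene-1,2-diol F6. Oxidation of the primary alcohol (SO3·pyridine/DMSO/Et3N, then NaClO2, NaH2PO4, 2-methylbut-2-ene) gives (2S)-2-hydroxy-5-methyl-2-(prop-2-en-1-yl)hex-5-enoic acid F7, and Me3SiCHN2 in methanol/toluene esterifies F7 to 5.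

3. Step 9 (silylmethyl addition for the Peterson methylenation). Addition to a ketone that is flanked by a quaternary carbon bearing a metal alkoxide may stall, and on warming the C1 alkoxide could trigger fragmentation of the C1–C2 ring bond with loss of bromide (the equatorial C3–Br bond is antiperiplanar to that bond). The fallback sets out from 14 and returns at 16; it caps the alkoxide and uses a direct titanium methylidene olefination. Me3SiOTf/2,6-lutidine (CH2Cl2, −78 °C) silylates the tertiary hydroxyl to give (4R)-1-[(1S,3R,4R)-3-bromo-4-chloro-4-methyl-1-(trimethylsilyloxy)cyclohexyl]-4-[(tert-butyldimethylsilyl)oxy]-5-methylhex-5-en-1-one F8. Petasis methylenation with Cp2TiMe2 (toluene, 65 °C) should give {[(1S,3R,4R)-3-bromo-1-[(5R)-5-[(tert-butyldimethylsilyl)oxy]-6-methylhepta-1,6-dien-2-yl]-4-chloro-4-methylcyclohexyl]oxy}trimethylsilane F9, and HF·pyridine in MeCN removes both silyl groups from F9 to give 16.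

Further compounds
F1 | step 5 | methyl (1S)-4-methyl-1-[(trifluoroacetyl)oxy]cyclohex-3-ene-1-carboxylate | COC(=O)[C@]1(OC(=O)C(F)(F)F)CCC(C)=CC1
F2 | step 5 | methyl (1S,3R,4R)-3-bromo-4-chloro-4-methyl-1-[(trifluoroacetyl)oxy]cyclohexane-1-carboxylate | COC(=O)[C@]1(OC(=O)C(F)(F)F)CC[C@@](C)(Cl)[C@H](Br)C1
F3 | step 5 | methyl (1S,3R,4R)-3-bromo-4-chloro-1-hydroxy-4-methylcyclohexane-1-carboxylate | COC(=O)[C@]1(O)CC[C@@](C)(Cl)[C@H](Br)C1
F4 | step 2 | 5-methyl-2-methylidenehex-5-en-1-ol | C=C(CO)CCC(C)=C
F5 | step 2 | [(2R)-2-(3-methylbut-3-en-1-yl)oxiran-2-yl]methanol | OC[C@@]1(CO1)CCC(C)=C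
F6 | step 2 | (2S)-5-methyl-2-(prop-2-en-1-yl)hex-5-ene-1,2-diol | OC[C@](CC=C)(O)CCC(C)=C
F7 | step 2 | (2S)-2-hydroxy-5-methyl-2-(prop-2-en-1-yl)hex-5-enoic acid | OC(=O)[C@](CC=C)(O)CCC(C)=C
F8 | step 9 | (4R)-1-[(1S,3R,4R)-3-bromo-4-chloro-4-methyl-1-(trimethylsilyloxy)cyclohexyl]-4-[(tert-butyldimethylsilyl)oxy]-5-methylhex-5-en-1-one | C=C(C)[C@H](O[Si](C)(C)C(C)(C)C)CCC(=O)[C@]1(O[Si](C)(C)C)CC[C@@](C)(Cl)[C@H](Br)C1
F9 | step 9 | {[(1S,3R,4R)-3-bromo-1-[(5R)-5-[(tert-butyldimethylsilyl)oxy]-6-methylhepta-1,6-dien-2-yl]-4-chloro-4-methylcyclohexyl]oxy}trimethylsilane | C=C(C)[C@H](O[Si](C)(C)C(C)(C)C)CCC(=C)[C@]1(O[Si](C)(C)C)CC[C@@](C)(Cl)[C@H](Br)C1
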